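**Strategy.** Everything rests on reading ring A as a Diels–Alder cyclohexene: its C1=C10 alkene together with the C4–C5 and C2–C3 bonds maps onto the ring B diene C5=C10–C1=C2 and a methacrolein C3=C4 unit. One catalysed intermolecular [4+2] therefore closes ring A, forms both bonds, sets the C4 quaternary centre and C5, and brings in C18 as a formyl group. Its precursor is (5R,6S)-6-allyl-5,6-dimethyl-1-vinylcyclohex-1-ene, which already carries C8, C9 and an allyl handle and is reached in three steps from 2-methylcyclohex-2-enone. After the cycloaddition the allyl group is grown into the (E)-allylic propionate through a terminal alkyne.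

Key step: step 4

Remark on the chemistry: terpenoid numbering (C1–C20) is used throughout; the "methyl face" of ring B is the face that carries the C8 and C9 methyl groups. The target is 4S,5S,8R,9S,13E, with C18 cis to H5 and the C9 side chain trans to both ring B methyl groups.

Assumption: the antipode of the phosphoramidite (step 1) and of the oxazaborolidinium catalyst (step 4) is assigned by analogy with simpler substrates; both antipodes are available, so a wrong sense would be corrected by using the mirror-image ligand or catalyst without changing the route.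

**Step 1**
Reactants: 1 2-methylcyclohex-2-en-1-one; 2 allyl bromide
Product: 5 (2S,3R)-2-allyl-2,3-dimethylcyclohexan-1-one, via aluminium enolate 3 (not isolated), via lithium aluminate 4 (not isolated)
Conditions: Me3Al, Cu(O2C-C4H3S) (CuTC, 2 mol %), (R)-(1,1'-binaphthalene-2,2'-diyl) N,N-bis[(S)-1-phenylethyl]phosphoramidite (4 mol %), Et2O, −30 °C; then MeLi, THF, −30 °C; then 2, −30 °C → rt
Reagents that add atoms: trimethylaluminium, C[Al](C)C
Why: Copper-catalysed asymmetric conjugate addition, in which the chiral phosphoramidite–copper methyl species selects the enone face and sets C8 as R, gives a regiodefined enolate that, once activated as the lithium aluminate, is C-allylated anti to the adjacent pseudoaxial C8 methyl group, so that the quaternary C9 forms with allyl trans and methyl cis to the C8 methyl (enolate trapping by alkylation).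

**Step 2**
Reactants: 5 (2S,3R)-2-allyl-2,3-dimethylcyclohexan-1-one
Product: 7 (5R,6S)-6-allyl-5,6-dimethylcyclohex-1-en-1-yl trifluoromethanesulfonate, via potassium enolate 6 (not isolated)
Conditions: KN(SiMe3)2, THF, −78 °C; PhNTf2, −78 → 0 °C
Reagents that add atoms: N-phenylbis(trifluoromethanesulfonimide), O=S(=O)(N(c1ccccc1)S(=O)(=O)C(F)(F)F)C(F)(F)F
Why: Only one α-carbon of the ketone carries hydrogen, so deprotonation and O-sulfonylation of the enolate (enol triflate formation) can give a single regioisomer and touches neither stereocentre.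

**Step 3**
Reactants: 7 (5R,6S)-6-allyl-5,6-dimethylcyclohex-1-en-1-yl trifluoromethanesulfonate; 8 tributyl(vinyl)stannane
Product: 9 (5R,6S)-6-allyl-5,6-dimethyl-1-vinylcyclohex-1-ene
Conditions: Pd(PPh3)4 (5 mol %), LiCl, THF, 65 °C
Reagents that add atoms: none
Why: Stille cross-coupling of a cyclohexenyl triflate with a vinylstannane, assisted by LiCl, is reliable even next to a quaternary carbon and installs the C1=C2 vinyl group without moving the ring alkene.

**Step 4**
Reactants: 9 (5R,6S)-6-allyl-5,6-dimethyl-1-vinylcyclohex-1-ene; 10 methacrolein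
Product: 11 (1S,5S,6R,8aS)-5-allyl-1,5,6-trimethyl-1,2,3,5,6,7,8,8a-octahydronaphthalene-1-carbaldehyde
Conditions: (S)-3,3-diphenyl-1-(o-tolyl)tetrahydro-1H,3H-pyrrolo[1,2-c][1,3,2]oxazaborole (20 mol %), Tf2NH (16 mol %), 10 (3 equiv), CH2Cl2, −78 → −40 °C
Reagents that add atoms: none
Why: A concerted, asynchronous [4+2] cycloaddition (enantioselective Diels–Alder reaction of an oxazaborolidinium-bound α-substituted acrolein) joins the semicyclic diene C5=C10–C1=C2 of 9 to the C3=C4 alkene of 10, the C2–C3 bond running ahead of the C4–C5 bond. Ring A closes as a six-membered carbocycle by intermolecular cycloaddition, both σ bonds being made in the one event and the new alkene appearing at C1=C10. C4 is set by the catalyst, which holds the s-trans enal through boron and a formyl C–H···O contact and leaves only the Re face of the α-carbon open. C5 follows from the exo placement of the bulky boron-bound formyl group, which makes C5 bond on the methyl face of ring B and puts H5 cis to C18 and trans to the C9 methyl. The ortho regiochemistry needed (C4 to the ring terminus C5, C3 to the vinyl CH2) is secured by the larger diene coefficient at the unsubstituted terminus C2 meeting the enal β-carbon, and exo selectivity by the α-methyl group together with the fully substituted C9, which crowds the endo space over C10. The quaternary C9 also holds the diene s-cis, and because C8 and C9 are already fixed, any stereochemical leak should appear as a separable diastereomer and not as an enantiomer.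

**Step 5**
Reactants: 11 (1S,5S,6R,8aS)-5-allyl-1,5,6-trimethyl-1,2,3,5,6,7,8,8a-octahydronaphthalene-1-carbaldehyde
Product: 12 (1S,5S,6R,8aS)-5-allyl-1,5,6-trimethyl-1,2,3,5,6,7,8,8a-octahydronaphthalene-1-carboxylic acid
Conditions: NaClO2, NaH2PO4, 2-methyl-2-butene, t-BuOH/H2O, 0 °C → rt
Reagents that add atoms: sodium chlorite, [Na+].[O-]Cl=O
Why: Pinnick oxidation converts the non-enolisable neopentyl aldehyde into the acid while 2-methyl-2-butene scavenges HOCl, so that the C1=C10 and allyl alkenes are not chlorinated.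

**Step 6**
Reactants: 12 (1S,5S,6R,8aS)-5-allyl-1,5,6-trimethyl-1,2,3,5,6,7,8,8a-octahydronaphthalene-1-carboxylic acid
Product: 13 2-(trimethylsilyl)ethyl (1S,5S,6R,8aS)-5-allyl-1,5,6-trimethyl-1,2,3,5,6,7,8,8a-octahydronaphthalene-1-carboxylate
Conditions: Me3SiCH2CH2OH, PPh3, DIAD, THF, 0 °C → rt
Reagents that add atoms: 2-(trimethylsilyl)ethanol, C[Si](C)(C)CCO
Why: In the Mitsunobu esterification the carboxylate is the nucleophile toward the activated primary alcohol, so the ester forms by O-alkylation regardless of the shielding of the C18 carbonyl, and the 2-(trimethylsilyl)ethyl group is chosen because fluoride later removes it at silicon and not at this hindered carbonyl.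

**Step 7**
Reactants: 13 2-(trimethylsilyl)ethyl (1S,5S,6R,8aS)-5-allyl-1,5,6-trimethyl-1,2,3,5,6,7,8,8a-octahydronaphthalene-1-carboxylate
Product: 15 2-(trimethylsilyl)ethyl (1S,5S,6R,8aS)-5-(3-hydroxypropyl)-1,5,6-trimethyl-1,2,3,5,6,7,8,8a-octahydronaphthalene-1-carboxylate, via alkylborane 14 (not isolated)
Conditions: 9-BBN, THF, 0 °C → rt; then aq. NaOH, H2O2, 0 °C
Reagents that add atoms: hydrogen peroxide, OO
Why: Hydroboration–oxidation with the bulky 9-BBN is anti-Markovnikov and selective for the monosubstituted allyl alkene over the hindered trisubstituted C1=C10 alkene, and the α-quaternary ester is inert to the borane and to the brief alkaline peroxide work-up.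

**Step 8**
Reactants: 15 2-(trimethylsilyl)ethyl (1S,5S,6R,8aS)-5-(3-hydroxypropyl)-1,5,6-trimethyl-1,2,3,5,6,7,8,8a-octahydronaphthalene-1-carboxylate
Product: 16 2-(trimethylsilyl)ethyl (1S,5S,6R,8aS)-1,5,6-trimethyl-5-(3-oxopropyl)-1,2,3,5,6,7,8,8a-octahydronaphthalene-1-carboxylate
Conditions: Dess–Martin periodinane, CH2Cl2, 0 °C → rt
Reagents that add atoms: none
Why: Dess–Martin oxidation takes the primary alcohol to the aldehyde under neutral, non-aqueous conditions without over-oxidation or migration of the C1=C10 alkene.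

**Step 9**
Reactants: 16 2-(trimethylsilyl)ethyl (1S,5S,6R,8aS)-1,5,6-trimethyl-5-(3-oxopropyl)-1,2,3,5,6,7,8,8a-octahydronaphthalene-1-carboxylate
Product: 17 2-(trimethylsilyl)ethyl (1S,5S,6R,8aS)-5-(but-3-yn-1-yl)-1,5,6-trimethyl-1,2,3,5,6,7,8,8a-octahydronaphthalene-1-carboxylate
Conditions: dimethyl (1-diazo-2-oxopropyl)phosphonate, K2CO3, MeOH, 0 °C → rt
Reagents that add atoms: dimethyl (1-diazo-2-oxopropyl)phosphonate, COP(=O)(OC)C(=[N+]=[N-])C(C)=O
Why: Seyferth–Gilbert homologation in its Ohira–Bestmann form generates the diazomethylphosphonate anion in the flask and converts the aldehyde into the terminal alkyne C13≡C14 under mild carbonate conditions that the hindered ester survives.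

**Step 10**
Reactants: 17 2-(trimethylsilyl)ethyl (1S,5S,6R,8aS)-5-(but-3-yn-1-yl)-1,5,6-trimethyl-1,2,3,5,6,7,8,8a-octahydronaphthalene-1-carboxylate
Product: 20 2-(trimethylsilyl)ethyl (1S,5S,6R,8aS)-5-[(3E)-5-hydroxy-3-methylpent-3-en-1-yl]-1,5,6-trimethyl-1,2,3,5,6,7,8,8a-octahydronaphthalene-1-carboxylate, via alkenylalane 18 (not isolated), via lithium alkenylaluminate 19 (not isolated)
Conditions: Me3Al, Cp2ZrCl2 (0.5 equiv), CH2Cl2, 0 °C → rt; volatiles removed; n-BuLi, THF/hexane, −78 °C; (CH2O)n, −78 °C → rt; aq. KNaC4H4O6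
Reagents that add atoms: trimethylaluminium, C[Al](C)C; formaldehyde (as paraformaldehyde), C=O
Why: Negishi zirconium-catalysed methylalumination adds CH3 and Al syn across the terminal alkyne with methyl on the internal carbon C13, and the derived lithium alkenylaluminate transfers its alkenyl group to formaldehyde with retention, which fixes the 13E geometry and installs C15 as the allylic alcohol.

**Step 11**
Reactants: 20 2-(trimethylsilyl)ethyl (1S,5S,6R,8aS)-5-[(3E)-5-hydroxy-3-methylpent-3-en-1-yl]-1,5,6-trimethyl-1,2,3,5,6,7,8,8a-octahydronaphthalene-1-carboxylate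
Product: 21 2-(trimethylsilyl)ethyl (1S,5S,6R,8aS)-1,5,6-trimethyl-5-[(3E)-3-methyl-5-(propanoyloxy)pent-3-en-1-yl]-1,2,3,5,6,7,8,8a-octahydronaphthalene-1-carboxylate
Conditions: (EtCO)2O, Et3N, DMAP (cat.), CH2Cl2, 0 °C → rt
Reagents that add atoms: propionic anhydride, CCC(=O)OC(=O)CC
Why: DMAP-catalysed acylation of the unhindered primary allylic alcohol by the anhydride is fast and leaves the silylethyl ester, both alkenes and all stereocentres untouched.

**Step 12**
Reactants: 21 2-(trimethylsilyl)ethyl (1S,5S,6R,8aS)-1,5,6-trimethyl-5-[(3E)-3-methyl-5-(propanoyloxy)pent-3-en-1-yl]-1,2,3,5,6,7,8,8a-octahydronaphthalene-1-carboxylate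
Product: 22 (1S,5S,6R,8aS)-1,5,6-trimethyl-5-[(3E)-3-methyl-5-(propanoyloxy)pent-3-en-1-yl]-1,2,3,5,6,7,8,8a-octahydronaphthalene-1-carboxylic acid (CNP0223570.1)
Conditions: Bu4NF, THF, 0 °C → rt; cold 0.5 M aq. HCl work-up
Reagents that add atoms: none
Why: Fluoride attacks silicon and the 2-(trimethylsilyl)ethyl ester fragments to Me3SiF, ethylene and the carboxylate (fluoride-induced β-elimination deprotection), a cleavage that needs no attack at the hindered C18 carbonyl and is mild enough to leave the allylic propionate in place.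

**Compound list**
1 | 2-methylcyclohex-2-en-1-one | CC1=CCCCC1=O | starting material
2 | allyl bromide | C=CCBr | starting material
3 | dimethylaluminium (3R)-2,3-dimethylcyclohex-1-en-1-olate | CC1=C(O[Al](C)C)CCC[C@H]1C | intermediate
4 | lithium trimethyl[(3R)-2,3-dimethylcyclohex-1-en-1-olato]aluminate | [Li+].CC1=C(O[Al-](C)(C)C)CCC[C@H]1C | intermediate
5 | (2S,3R)-2-allyl-2,3-dimethylcyclohexan-1-one | C=CC[C@]1(C)C(=O)CCC[C@H]1C | intermediate
6 | potassium (5R,6S)-6-allyl-5,6-dimethylcyclohex-1-en-1-olate | [K+].C=CC[C@]1(C)C([O-])=CCC[C@H]1C | intermediate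
7 | (5R,6S)-6-allyl-5,6-dimethylcyclohex-1-en-1-yl trifluoromethanesulfonate | C=CC[C@]1(C)C(OS(=O)(=O)C(F)(F)F)=CCC[C@H]1C | intermediate
8 | tributyl(vinyl)stannane | C=C[Sn](CCCC)(CCCC)CCCC | starting material
9 | (5R,6S)-6-allyl-5,6-dimethyl-1-vinylcyclohex-1-ene | C=CC[C@]1(C)C(C=C)=CCC[C@H]1C | intermediate
10 | methacrolein (2-methylprop-2-enal) | C=C(C)C=O | starting material
11 | (1S,5S,6R,8aS)-5-allyl-1,5,6-trimethyl-1,2,3,5,6,7,8,8a-octahydronaphthalene-1-carbaldehyde | C=CC[C@]1(C)C2=CCC[C@](C)(C=O)[C@H]2CC[C@H]1C | intermediate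
12 | (1S,5S,6R,8aS)-5-allyl-1,5,6-trimethyl-1,2,3,5,6,7,8,8a-octahydronaphthalene-1-carboxylic acid | C=CC[C@]1(C)C2=CCC[C@](C)(C(=O)O)[C@H]2CC[C@H]1C | intermediate
13 | 2-(trimethylsilyl)ethyl (1S,5S,6R,8aS)-5-allyl-1,5,6-trimethyl-1,2,3,5,6,7,8,8a-octahydronaphthalene-1-carboxylate | C=CC[C@]1(C)C2=CCC[C@](C)(C(=O)OCC[Si](C)(C)C)[C@H]2CC[C@H]1C | intermediate
14 | 9-alkyl-9-borabicyclo[3.3.1]nonane adduct of 13 (boron on the terminal carbon C13) | C1CCC2CCCC1B2CCC[C@]1(C)C2=CCC[C@](C)(C(=O)OCC[Si](C)(C)C)[C@H]2CC[C@H]1C | intermediate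
15 | 2-(trimethylsilyl)ethyl (1S,5S,6R,8aS)-5-(3-hydroxypropyl)-1,5,6-trimethyl-1,2,3,5,6,7,8,8a-octahydronaphthalene-1-carboxylate | OCCC[C@]1(C)C2=CCC[C@](C)(C(=O)OCC[Si](C)(C)C)[C@H]2CC[C@H]1C | intermediate
16 | 2-(trimethylsilyl)ethyl (1S,5S,6R,8aS)-1,5,6-trimethyl-5-(3-oxopropyl)-1,2,3,5,6,7,8,8a-octahydronaphthalene-1-carboxylate | O=CCC[C@]1(C)C2=CCC[C@](C)(C(=O)OCC[Si](C)(C)C)[C@H]2CC[C@H]1C | intermediate
17 | 2-(trimethylsilyl)ethyl (1S,5S,6R,8aS)-5-(but-3-yn-1-yl)-1,5,6-trimethyl-1,2,3,5,6,7,8,8a-octahydronaphthalene-1-carboxylate | C#CCC[C@]1(C)C2=CCC[C@](C)(C(=O)OCC[Si](C)(C)C)[C@H]2CC[C@H]1C | intermediate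
18 | 2-(trimethylsilyl)ethyl (1S,5S,6R,8aS)-5-[(3E)-4-(dimethylalumanyl)-3-methylbut-3-en-1-yl]-1,5,6-trimethyl-1,2,3,5,6,7,8,8a-octahydronaphthalene-1-carboxylate | C[Al](C)/C=C(\C)CC[C@]1(C)C2=CCC[C@](C)(C(=O)OCC[Si](C)(C)C)[C@H]2CC[C@H]1C | intermediate
19 | lithium butyl(dimethyl)aluminate of 18 (butyl added to aluminium) | [Li+].CCCC[Al-](C)(C)/C=C(\C)CC[C@]1(C)C2=CCC[C@](C)(C(=O)OCC[Si](C)(C)C)[C@H]2CC[C@H]1C | intermediate
20 | 2-(trimethylsilyl)ethyl (1S,5S,6R,8aS)-5-[(3E)-5-hydroxy-3-methylpent-3-en-1-yl]-1,5,6-trimethyl-1,2,3,5,6,7,8,8a-octahydronaphthalene-1-carboxylate | OC/C=C(\C)CC[C@]1(C)C2=CCC[C@](C)(C(=O)OCC[Si](C)(C)C)[C@H]2CC[C@H]1C | intermediate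
21 | 2-(trimethylsilyl)ethyl (1S,5S,6R,8aS)-1,5,6-trimethyl-5-[(3E)-3-methyl-5-(propanoyloxy)pent-3-en-1-yl]-1,2,3,5,6,7,8,8a-octahydronaphthalene-1-carboxylate | CCC(=O)OC/C=C(\C)CC[C@]1(C)C2=CCC[C@](C)(C(=O)OCC[Si](C)(C)C)[C@H]2CC[C@H]1C | intermediate
22 | (1S,5S,6R,8aS)-1,5,6-trimethyl-5-[(3E)-3-methyl-5-(propanoyloxy)pent-3-en-1-yl]-1,2,3,5,6,7,8,8a-octahydronaphthalene-1-carboxylic acid (CNP0223570.1) | CCC(=O)OC/C=C(\C)CC[C@]1(C)C2=CCC[C@](C)(C(=O)O)[C@H]2CC[C@H]1C | target

**Total step count:** 12. **Longest linear sequence:** 12 steps (1 → 22).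

**Steps most likely to fail**

Step 4. The sterically loaded cycloaddition (a quaternary C4 forming next to C5, a quaternary C9 next to C10) may stall at the low temperature at which the bound enal is best differentiated. On warming, the acid-activated catalyst could degrade the diene and blur exo and face discrimination.

Step 1. The aluminium enolate may alkylate sluggishly even after activation, so that proton exchange with the product, O-allylation or double allylation erode the yield and the trans selectivity at C9. The fallback sets out from enone 1 and comes back at ketone 5. The same copper-catalysed conjugate methylation is run, but enolate 3 is quenched with Me3SiOTf and the silyl enol ether trimethyl{[(3R)-2,3-dimethylcyclohex-1-en-1-yl]oxy}silane F1 is isolated. Treatment of F1 with MeLi in THF then releases the aluminium-free lithium (3R)-2,3-dimethylcyclohex-1-en-1-olate F2, which is alkylated with allyl bromide 2 (THF/DMPU, −78 → 0 °C) in the classical regiospecific enolate alkylation, again anti to the C8 methyl, to give 5.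

Step 10. Transfer of the alkenyl group from aluminium to formaldehyde may be incomplete or unselective (protonolysis to the 2-methylalk-1-ene, competing methyl or butyl transfer, or attack of n-BuLi at the ester). The fallback sets out from alkyne 17 and comes back at allylic alcohol 20. The methylalumination is run as before to alkenylalane 18, which is quenched with I2 (THF, −30 °C) to give, with retention, the vinyl iodide 2-(trimethylsilyl)ethyl (1S,5S,6R,8aS)-5-[(3E)-4-iodo-3-methylbut-3-en-1-yl]-1,5,6-trimethyl-1,2,3,5,6,7,8,8a-octahydronaphthalene-1-carboxylate F3. A Stille hydroxymethylation of F3 with (tributylstannyl)methanol and Pd(PPh3)4 in dioxane at 90 °C then forms the C14–C15 bond by cross-coupling instead of carbonyl addition and delivers 20 with the 13E geometry intact.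

**Further compounds**
F1 | step 1 | trimethyl{[(3R)-2,3-dimethylcyclohex-1-en-1-yl]oxy}silane | CC1=C(O[Si](C)(C)C)CCC[C@H]1C
F2 | step 1 | lithium (3R)-2,3-dimethylcyclohex-1-en-1-olate | [Li+].CC1=C([O-])CCC[C@H]1C
F3 | step 10 | 2-(trimethylsilyl)ethyl (1S,5S,6R,8aS)-5-[(3E)-4-iodo-3-methylbut-3-en-1-yl]-1,5,6-trimethyl-1,2,3,5,6,7,8,8a-octahydronaphthalene-1-carboxylate | I/C=C(\C)CC[C@]1(C)C2=CCC[C@](C)(C(=O)OCC[Si](C)(C)C)[C@H]2CC[C@H]1C
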